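A percent per second belongs to one charge of D, so Monday's fall of D is carried to another flask in M/s.

| flask | D | J | E | remark | time |
|---|---|---|---|---|---|
| Monday's | 0.13 M | 0.101 M | 0.168 M | run made earlier |  |
| flask | 0.084 M | 0.101 M | 0.168 M |  | 2.0 min |

Monday's run (percent of the D charged)

| time / s | Q / % | D / % |
|---|---|---|
| 10.0 | 19 | 75 |
| 12.0 | 20 | 66 |
| 15.0 | 31 | 62 |
| 20.0 | 38 | 52 |
| 25.0 | 48 | 38 |

(readings scatter by 2 percentage points)

- given per volume of solution although it is solid: D
- at the start none of D is in solution

- when, up to 2.0 min, the flask holds most Q
- the amount of Q, in percent of the D charged, at that time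

The reckoning below is built up one process at a time.

1. Dissolving. D falls about evenly in Monday's run, a zero-order feed. Its mean rate up to the last reading is 0.00322 M/s. The first reading gives 0.00325 M/s, so replacing the curve by its mean costs little. The flask has Monday's J and E; at that rate its D lasts 26.1 s. This is the clearing time, the charge of D divided by the feed rate. The reckoning so far puts Q at 100% at the clearing time.

2. The gap. Q gained per D lost in Monday's run reads 77.4% at the last reading and 76.0% at the first, both with their scatter. Carried to the flask, that share lowers this reckoning's peak to about 77.4%.

3. The rest. Monday's D still reads 38% at the last reading, at 25.0 s, so what follows clearing is unread in that run. This reckoning puts the most Q near 0.434 min, at about 77.4%.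

The forecast gives 0.6 min and 76%, later than this reckoning, and calls the time “uncertain on the late side”.

The flask holds most Q at 0.519 min, namely 74.6%, with D at 0% and G at 5.80%.

    G + J → Q (k = 5.50 /M/s)
    G + E → Z (k = 0.0920 /M/s)
    D ⇌ G, rate k3*(cs3 - [G]) while solid is left; crystals form when [G] > cs3 (solubility = 33.0 mM, k = 0.130 /s)
    G → L (k = 1.00 × 10⁻⁴ /s)
    Q → X (k = 0.0110 /s)

The forecast's amount stands within its margin, but its time is 1.16 times the flask's. The flask's best time is 1.20 clearing times.

The same flask read at 50 s stands at 1.92 clearing times, past that peak, so its Q should read below the best. It holds 64.8% against a highest 74.6%.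

Readings and results come from a simulation for substances that don't exist, noise included.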